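**Retrosynthetic overview** (target numbering: ring C1–C14 with C1 the stereocentre, C15 the side-chain carbon bearing =CH2)
- The only ring, the 14-membered carbocycle, is closed last at the C9–C10 single bond. This bond joins two allylic methylenes flanked by the E-C7=C8 and Z-C11=C12 alkenes, so a C10 allylic phenylsulfonyl carbanion can displace a C9 primary allylic bromide; the sulfone is then removed reductively.
- The seco chain comes from a Z-selective Still–Gennari olefination (C3=C4) of a C3 aldehyde with a C4–C9 phosphonate made from 5-bromo-2-methylpent-2-ene (C4–C5 by phosphonate alkylation).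
- C1 is set by rhodium/(S)-BINAP conjugate addition of a sulcatone-derived alkenyltrifluoroborate (C15 unit) to a nerol-derived E-enoate (C10–C14, C1–C3).
- C4 is carried as CH2OSi(t-Bu)Ph2 and oxidised to CO2H at the end.

Key step: step 20

Remark on the chemistry: target atom numbers are used for all intermediates. The C10 stereocentre made in the ring closure is removed again in step 21, so no control is planned for it.

**Step 1**
Reactants: 1 nerol
Product: 2 neryl 4-methoxybenzyl ether
Conditions: NaH, 4-methoxybenzyl chloride, Bu4NI (cat.), THF/DMF, 0 °C to rt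
Reagents that add atoms: 4-methoxybenzyl chloride, COc1ccc(CCl)cc1
Why: Williamson etherification of the primary allylic alkoxide masks the C10 oxygen with a group that can later be removed oxidatively beside silyl ethers.

**Step 2**
Reactants: 2 neryl 4-methoxybenzyl ether
Product: 3 distal (6,7-) epoxide of 2, racemic at the oxirane carbon
Conditions: mCPBA (1.05 equiv), CH2Cl2, −20 to 0 °C
Reagents that add atoms: 3-chloroperbenzoic acid, OOC(=O)c1cccc(Cl)c1
Why: Prilezhaev epoxidation should occur at the more electron-rich distal trisubstituted alkene, the C11=C12 alkene being deactivated by the allylic ether oxygen; the new oxirane stereocentre is irrelevant because that carbon is cleaved in step 3.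

**Step 3**
Reactants: 3 distal epoxide
Product: 4 (4Z)-6-[(4-methoxybenzyl)oxy]-4-methylhex-4-enal (C1 aldehyde, C10–C14)
Conditions: H5IO6, THF/H2O, 0 °C
Reagents that add atoms: none
Why: Acid-mediated epoxide hydrolysis (water enters at the tertiary carbon) followed by Malaprade glycol cleavage releases acetone and the aldehyde that becomes C1.

**Step 4**
Reactants: 4 C1 aldehyde; 5 isopropyl 2-(diethoxyphosphoryl)acetate
Product: 6 isopropyl (2E,6Z)-8-[(4-methoxybenzyl)oxy]-6-methylocta-2,6-dienoate
Conditions: LiCl, DBU, MeCN, 0 °C to rt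
Reagents that add atoms: none
Why: Horner–Wadsworth–Emmons olefination under Masamune–Roush conditions should give the E-enoate (C1=C2, ester carbon C3) from the stabilised phosphonate under mild base.

**Step 5**
Reactants: 7 6-methylhept-5-en-2-one (sulcatone)
Product: 9 6-methylhepta-1,5-dien-2-yl trifluoromethanesulfonate, via lithium enolate 8 (not isolated)
Conditions: LiN(i-Pr)2, THF, −78 °C; then PhNTf2, −78 to 0 °C
Reagents that add atoms: N-phenylbis(trifluoromethanesulfonimide), O=S(=O)(N(c1ccccc1)S(=O)(=O)C(F)(F)F)C(F)(F)F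
Why: Kinetic deprotonation on the methyl side of the methyl ketone and O-triflation of the less substituted enolate give the 1,1-disubstituted alkenyl triflate.

**Step 6**
Reactants: 9 alkenyl triflate
Product: 10 4,4,5,5-tetramethyl-2-(6-methylhepta-1,5-dien-2-yl)-1,3,2-dioxaborolane
Conditions: bis(pinacolato)diboron, PdCl2(PPh3)2 (3 mol %), PPh3, KOPh, toluene, 50 °C
Reagents that add atoms: bis(pinacolato)diboron, CC1(C)OB(B2OC(C)(C)C(C)(C)O2)OC1(C)C
Why: Miyaura borylation (oxidative addition of zerovalent palladium into the alkenyl C–O bond, transmetalation with the diboron, reductive elimination) replaces triflate by boron with the alkene position kept.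

**Step 7**
Reactants: 10 alkenyl pinacol boronate
Product: 11 potassium trifluoro(6-methylhepta-1,5-dien-2-yl)borate
Conditions: KHF2, MeOH/H2O, rt
Reagents that add atoms: potassium hydrogen difluoride, [K+].F[H-]F
Why: Fluoride exchange at boron gives the bench-stable trifluoroborate, which hydrolyses slowly in aqueous media and transmetalates cleanly to rhodium.

**Step 8**
Reactants: 6 E-enoate; 11 potassium alkenyltrifluoroborate
Product: 12 isopropyl (3R,6Z)-8-[(4-methoxybenzyl)oxy]-6-methyl-3-(6-methylhepta-1,5-dien-2-yl)oct-6-enoate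
Conditions: [Rh(C8H12)2]BF4 (3 mol %), (S)-BINAP (3.3 mol %), toluene/H2O (10:1), 100 °C
Reagents that add atoms: none
Why: In this Hayashi–Miyaura conjugate addition the alkenylrhodium–BINAP species inserts the E-enoate and the resulting rhodium enolate is protonated by water; the (S)-ligand should deliver the alkenyl group to the α-si face of the E-enoate (the sense that turns E-crotonates into (R)-3-substituted butanoates), which sets C1 as R.

**Step 9**
Reactants: 12 conjugate adduct ester
Product: 13 (3R,6Z)-8-[(4-methoxybenzyl)oxy]-6-methyl-3-(6-methylhepta-1,5-dien-2-yl)oct-6-enal (C3 aldehyde)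
Conditions: i-Bu2AlH (1.1 equiv), CH2Cl2, −78 °C
Reagents that add atoms: none
Why: Partial ester reduction through the tetrahedral aluminium hemiacetal, stable at −78 °C, should give the aldehyde on work-up; C1 is β to the carbonyl and cannot epimerise.

**Step 10**
Reactants: 14 5-bromo-2-methylpent-2-ene
Product: 15 (2E)-5-bromo-2-methylpent-2-en-1-ol
Conditions: SeO2 (0.3 equiv), t-BuOOH, salicylic acid (cat.), CH2Cl2, rt, partial conversion
Reagents that add atoms: tert-butyl hydroperoxide, CC(C)(C)OO (terminal oxidant; the oxygen is passed on by catalytic SeO2, O=[Se]=O)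
Why: Catalytic SeO2 allylic oxidation (ene reaction, then [2,3]-sigmatropic shift) hydroxylates the methyl group trans to the chain, giving the E-allylic alcohol that carries the C9 oxygen and the E-C7=C8 alkene.

**Step 11**
Reactants: 15 E-allylic alcohol
Product: 16 {[(2E)-5-bromo-2-methylpent-2-en-1-yl]oxy}(tert-butyl)dimethylsilane
Conditions: tert-butyldimethylsilyl chloride, imidazole, CH2Cl2, 0 °C to rt
Reagents that add atoms: tert-butyldimethylsilyl chloride, CC(C)(C)[Si](C)(C)Cl
Why: Standard silylation of the primary allylic alcohol under conditions that leave the homoallylic bromide intact.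

**Step 12**
Reactants: 16 bromide; 17 methyl 2-[bis(2,2,2-trifluoroethoxy)phosphoryl]acetate (in excess)
Product: 19 methyl (5E)-2-[bis(2,2,2-trifluoroethoxy)phosphoryl]-7-[(tert-butyldimethylsilyl)oxy]-6-methylhept-5-enoate, via sodium phosphonate 18 (not isolated)
Conditions: NaH, DMF, 0 °C; then 16, Bu4NI (cat.), 50 °C
Reagents that add atoms: none
Why: C-alkylation of the sodium phosphonoacetate by the primary homoallylic bromide (iodide-assisted SN2) forms C4–C5, and the excess of 17 limits dialkylation.

**Step 13**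
Reactants: 13 C3 aldehyde; 19 C4–C9 phosphonate
Product: 21 seco methyl ester (1R,3Z,7E,11Z; CO2Me on C4 cis to C2, C9 OSi(t-Bu)Me2, C10 O-4-methoxybenzyl), via potassium phosphonate 20 (not isolated)
Conditions: KN(SiMe3)2, 18-crown-6, THF, −78 °C; then 13, −78 °C
Reagents that add atoms: none
Why: In this Still–Gennari olefination the electron-poor trifluoroethyl phosphonate with a dissociated potassium counter-ion eliminates from the kinetically formed oxaphosphetane, which should give the Z-enoate with CO2Me cis to C2, the geometry of C3=C4 in the target.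

**Step 14**
Reactants: 21 seco methyl ester
Product: 22 seco allylic alcohol (CH2OH on C4)
Conditions: i-Bu2AlH (2.5 equiv), CH2Cl2, −78 °C
Reagents that add atoms: none
Why: 1,2-Reduction of the conjugated ester by excess aluminium hydride gives the allylic alcohol with the alkene geometry unchanged.

**Step 15**
Reactants: 22 seco allylic alcohol
Product: 23 C4 tert-butyldiphenylsilyl ether
Conditions: tert-butyl(chloro)diphenylsilane, imidazole, DMF, rt
Reagents that add atoms: tert-butyl(chloro)diphenylsilane, CC(C)(C)[Si](Cl)(c1ccccc1)c1ccccc1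
Why: Silylation gives a C4 group without acidic C–H bonds that survives the acid used later at C9 and the hydride used for desulfonylation.

**Step 16**
Reactants: 23 fully protected seco triol
Product: 24 C10 alcohol
Conditions: DDQ, CH2Cl2/pH 7 buffer, 0 °C
Reagents that add atoms: none
Why: Oxidative cleavage of the 4-methoxybenzyl ether (hydride abstraction to the oxocarbenium ion, then hydrolysis) should leave both silyl ethers and the isolated alkenes untouched under buffered conditions.

**Step 17**
Reactants: 24 C10 alcohol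
Product: 26 C10 phenyl sulfone (Z-allylic), via allylic chloride 25 (not isolated)
Conditions: MeSO2Cl, 2,4,6-collidine, LiCl, DMF, 0 °C; then PhSO2Na, rt
Reagents that add atoms: sodium benzenesulfinate, [Na+].[O-]S(=O)c1ccccc1; lithium chloride, [Li+].[Cl-] (chlorine of intermediate 25 only)
Why: The mesylate formed in situ is displaced by chloride without allylic transposition and sulfinate then displaces the primary allylic chloride through sulfur by SN2, so the Z geometry of C11=C12 is kept.

**Step 18**
Reactants: 26 C10 sulfone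
Product: 27 C9 alcohol
Conditions: pyridinium p-toluenesulfonate, MeOH, rt
Reagents that add atoms: none
Why: Acid-catalysed methanolysis removes the more labile tert-butyldimethylsilyl ether, while the tert-butyldiphenylsilyl ether and the sulfone are stable.

**Step 19**
Reactants: 27 C9 alcohol
Product: 28 seco Z-allylic sulfone–E-allylic bromide
Conditions: CBr4, PPh3, CH2Cl2, 0 °C
Reagents that add atoms: carbon tetrabromide, BrC(Br)(Br)Br
Why: Appel bromination of the primary allylic alcohol under neutral conditions gives the E-allylic bromide without transposition.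

**Step 20**
Reactants: 28 seco bromo sulfone
Product: 30 14-membered C10 phenyl sulfone (both C10 epimers), via potassium sulfonyl carbanion 29 (not isolated)
Conditions: KN(SiMe3)2 (1.3 equiv), THF, −78 °C, 28 added over 8 h to ca. 0.002 M; then to −20 °C
Reagents that add atoms: none
Why: KN(SiMe3)2 removes the C10–H that is both allylic and α to the sulfonyl group, and the potassium sulfonyl allyl anion 29 displaces bromide at the primary allylic C9 by SN2, forming C9–C10. The closest known reaction type is the intramolecular alkylation of sulfone-stabilised allylic carbanions by allylic halides used to close 14-membered cembranoid carbocycles. The 14-membered ring closes end to end in an exo-tet mode at high dilution, where ring closure should outrun intermolecular alkylation and the three preset trisubstituted alkenes restrict the chain. The new C10 stereocentre is not controlled and need not be, since both epimers converge on 31 in step 21, while C1 is a remote spectator. The step needs α- rather than γ-alkylation (secured by the charge at the sulfur-bearing carbon and the tertiary nature of C12), direct rather than allylic displacement (secured by the unhindered primary C9 against the substituted C7) and retention of the Z-C11=C12 geometry (secured by the configurational stability of the sulfonyl allyl anion at −78 °C). No other acidic C–H competes because C4 is a silyloxymethyl group.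

**Step 21**
Reactants: 30 macrocyclic sulfone
Product: 31 macrocyclic C4 silyl ether (1R,3Z,7E,11Z)
Conditions: PdCl2[Ph2P(CH2)3PPh2] (10 mol %), LiBHEt3 (3 equiv), THF, 0 °C to rt
Reagents that add atoms: none
Why: Zerovalent palladium formed in situ ionises the allylic sulfone to a π-allylpalladium complex over C10–C12 and hydride is delivered to the less substituted terminus C10, so C11=C12 stays in place and stays Z because syn–anti exchange would need a σ-bond at the tertiary C12; this is the known palladium-catalysed hydride desulfonylation of allylic sulfones.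

**Step 22**
Reactants: 31 macrocyclic silyl ether
Product: 32 [(1Z,4R,7Z,11E)-7,11-dimethyl-4-(6-methylhepta-1,5-dien-2-yl)cyclotetradeca-1,7,11-trien-1-yl]methanol
Conditions: Bu4NF, THF, rt
Reagents that add atoms: none
Why: Fluoride cleaves the Si–O bond and frees the primary allylic alcohol without affecting the triene.

**Step 23**
Reactants: 32 macrocyclic allylic alcohol
Product: 33 (1Z,4R,7Z,11E)-7,11-dimethyl-4-(6-methylhepta-1,5-dien-2-yl)cyclotetradeca-1,7,11-triene-1-carbaldehyde
Conditions: MnO2 (excess), CH2Cl2, rt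
Reagents that add atoms: none
Why: Heterogeneous MnO2 oxidises the allylic alcohol selectively under neutral conditions, which should keep the geometry of the C3=C4 enal; the aldehyde is used at once.

**Step 24**
Reactants: 33 macrocyclic enal
Product: 34 (1Z,4R,7Z,11E)-7,11-dimethyl-4-(6-methylhepta-1,5-dien-2-yl)cyclotetradeca-1,7,11-triene-1-carboxylic acid (CNP0269207.1)
Conditions: NaClO2, NaH2PO4, 2-methylbut-2-ene, t-BuOH/H2O, 0 °C to rt
Reagents that add atoms: sodium chlorite, [Na+].[O-]Cl=O
Why: Pinnick oxidation converts the enal into the acid through the chlorite adduct, and the alkene scavenger removes hypochlorous acid so that the ring alkenes and the C3=C4 geometry are preserved.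

**Compound list**
1 | nerol, (2Z)-3,7-dimethylocta-2,6-dien-1-ol | CC(C)=CCC/C(C)=C\CO | starting material
2 | neryl 4-methoxybenzyl ether | CC(C)=CCC/C(C)=C\COCc1ccc(OC)cc1 | intermediate
3 | 3-{(3Z)-5-[(4-methoxybenzyl)oxy]-3-methylpent-3-en-1-yl}-2,2-dimethyloxirane (racemic at the oxirane carbon) | CC1(C)OC1CC/C(C)=C\COCc1ccc(OC)cc1 | intermediate
4 | (4Z)-6-[(4-methoxybenzyl)oxy]-4-methylhex-4-enal | O=CCC/C(C)=C\COCc1ccc(OC)cc1 | intermediate
5 | isopropyl 2-(diethoxyphosphoryl)acetate | CCOP(=O)(OCC)CC(=O)OC(C)C | starting material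
6 | isopropyl (2E,6Z)-8-[(4-methoxybenzyl)oxy]-6-methylocta-2,6-dienoate | CC(C)OC(=O)/C=C/CC/C(C)=C\COCc1ccc(OC)cc1 | intermediate
7 | 6-methylhept-5-en-2-one (sulcatone) | CC(=O)CCC=C(C)C | starting material
8 | lithium 6-methylhepta-1,5-dien-2-olate | C=C(CCC=C(C)C)O[Li] | intermediate
9 | 6-methylhepta-1,5-dien-2-yl trifluoromethanesulfonate | C=C(CCC=C(C)C)OS(=O)(=O)C(F)(F)F | intermediate
10 | 4,4,5,5-tetramethyl-2-(6-methylhepta-1,5-dien-2-yl)-1,3,2-dioxaborolane | C=C(CCC=C(C)C)B1OC(C)(C)C(C)(C)O1 | intermediate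
11 | potassium trifluoro(6-methylhepta-1,5-dien-2-yl)borate | C=C(CCC=C(C)C)[B-](F)(F)F.[K+] | intermediate
12 | isopropyl (3R,6Z)-8-[(4-methoxybenzyl)oxy]-6-methyl-3-(6-methylhepta-1,5-dien-2-yl)oct-6-enoate | C=C(CCC=C(C)C)[C@H](CC/C(C)=C\COCc1ccc(OC)cc1)CC(=O)OC(C)C | intermediate
13 | (3R,6Z)-8-[(4-methoxybenzyl)oxy]-6-methyl-3-(6-methylhepta-1,5-dien-2-yl)oct-6-enal | C=C(CCC=C(C)C)[C@H](CC/C(C)=C\COCc1ccc(OC)cc1)CC=O | intermediate
14 | 5-bromo-2-methylpent-2-ene | CC(C)=CCCBr | starting material
15 | (2E)-5-bromo-2-methylpent-2-en-1-ol | OC/C(C)=C/CCBr | intermediate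
16 | {[(2E)-5-bromo-2-methylpent-2-en-1-yl]oxy}(tert-butyl)dimethylsilane | CC(C)(C)[Si](C)(C)OC/C(C)=C/CCBr | intermediate
17 | methyl 2-[bis(2,2,2-trifluoroethoxy)phosphoryl]acetate | COC(=O)CP(=O)(OCC(F)(F)F)OCC(F)(F)F | starting material
18 | sodium salt of 17 (phosphonoacetate carbanion) | COC(=O)[CH-]P(=O)(OCC(F)(F)F)OCC(F)(F)F.[Na+] | intermediate
19 | methyl (5E)-2-[bis(2,2,2-trifluoroethoxy)phosphoryl]-7-[(tert-butyldimethylsilyl)oxy]-6-methylhept-5-enoate (racemic at C2) | COC(=O)C(CC/C=C(\C)CO[Si](C)(C)C(C)(C)C)P(=O)(OCC(F)(F)F)OCC(F)(F)F | intermediate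
20 | potassium salt of 19 (phosphonate carbanion) | COC(=O)[C-](CC/C=C(\C)CO[Si](C)(C)C(C)(C)C)P(=O)(OCC(F)(F)F)OCC(F)(F)F.[K+] | intermediate
21 | seco methyl ester, methyl (2Z,5R,8Z)-2-{(3E)-5-[(tert-butyldimethylsilyl)oxy]-4-methylpent-3-en-1-yl}-10-[(4-methoxybenzyl)oxy]-8-methyl-5-(6-methylhepta-1,5-dien-2-yl)deca-2,8-dienoate | C=C(CCC=C(C)C)[C@H](CC/C(C)=C\COCc1ccc(OC)cc1)C/C=C(\C(=O)OC)CC/C=C(\C)CO[Si](C)(C)C(C)(C)C | intermediate
22 | seco allylic alcohol (as 21 with CH2OH on C4; 1R,3Z,7E,11Z) | C=C(CCC=C(C)C)[C@H](CC/C(C)=C\COCc1ccc(OC)cc1)C/C=C(\CO)CC/C=C(\C)CO[Si](C)(C)C(C)(C)C | intermediate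
23 | seco C4 tert-butyldiphenylsilyl ether (C9 OSi(t-Bu)Me2, C10 O-4-methoxybenzyl) | C=C(CCC=C(C)C)[C@H](CC/C(C)=C\COCc1ccc(OC)cc1)C/C=C(\CO[Si](c1ccccc1)(c1ccccc1)C(C)(C)C)CC/C=C(\C)CO[Si](C)(C)C(C)(C)C | intermediate
24 | seco C10 alcohol | C=C(CCC=C(C)C)[C@H](CC/C(C)=C\CO)C/C=C(\CO[Si](c1ccccc1)(c1ccccc1)C(C)(C)C)CC/C=C(\C)CO[Si](C)(C)C(C)(C)C | intermediate
25 | seco C10 allylic chloride | C=C(CCC=C(C)C)[C@H](CC/C(C)=C\CCl)C/C=C(\CO[Si](c1ccccc1)(c1ccccc1)C(C)(C)C)CC/C=C(\C)CO[Si](C)(C)C(C)(C)C | intermediate
26 | seco C10 phenyl sulfone (C9 OSi(t-Bu)Me2) | C=C(CCC=C(C)C)[C@H](CC/C(C)=C\CS(=O)(=O)c1ccccc1)C/C=C(\CO[Si](c1ccccc1)(c1ccccc1)C(C)(C)C)CC/C=C(\C)CO[Si](C)(C)C(C)(C)C | intermediate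
27 | seco C10 sulfone C9 alcohol | C=C(CCC=C(C)C)[C@H](CC/C(C)=C\CS(=O)(=O)c1ccccc1)C/C=C(\CO[Si](c1ccccc1)(c1ccccc1)C(C)(C)C)CC/C=C(\C)CO | intermediate
28 | seco Z-allylic sulfone–E-allylic bromide (C4 CH2OSi(t-Bu)Ph2 cis to C2; 1R) | C=C(CCC=C(C)C)[C@H](CC/C(C)=C\CS(=O)(=O)c1ccccc1)C/C=C(\CO[Si](c1ccccc1)(c1ccccc1)C(C)(C)C)CC/C=C(\C)CBr | intermediate
29 | potassium C10 sulfonyl carbanion of 28 | C=C(CCC=C(C)C)[C@H](CC/C(C)=C\[CH-]S(=O)(=O)c1ccccc1)C/C=C(\CO[Si](c1ccccc1)(c1ccccc1)C(C)(C)C)CC/C=C(\C)CBr.[K+] | intermediate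
30 | 14-membered C10 phenyl sulfone (C10 epimers; 1R,3Z,7E,11Z) | C=C(CCC=C(C)C)[C@H]1C/C=C(\CO[Si](c2ccccc2)(c2ccccc2)C(C)(C)C)CC/C=C(\C)CC(S(=O)(=O)c2ccccc2)/C=C(/C)CC1 | intermediate
31 | tert-butyl{[(1Z,4R,7Z,11E)-7,11-dimethyl-4-(6-methylhepta-1,5-dien-2-yl)cyclotetradeca-1,7,11-trien-1-yl]methoxy}diphenylsilane | C=C(CCC=C(C)C)[C@H]1C/C=C(\CO[Si](c2ccccc2)(c2ccccc2)C(C)(C)C)CC/C=C(\C)CC/C=C(/C)CC1 | intermediate
32 | [(1Z,4R,7Z,11E)-7,11-dimethyl-4-(6-methylhepta-1,5-dien-2-yl)cyclotetradeca-1,7,11-trien-1-yl]methanol | C=C(CCC=C(C)C)[C@H]1C/C=C(\CO)CC/C=C(\C)CC/C=C(/C)CC1 | intermediate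
33 | (1Z,4R,7Z,11E)-7,11-dimethyl-4-(6-methylhepta-1,5-dien-2-yl)cyclotetradeca-1,7,11-triene-1-carbaldehyde | C=C(CCC=C(C)C)[C@H]1C/C=C(\C=O)CC/C=C(\C)CC/C=C(/C)CC1 | intermediate
34 | (1Z,4R,7Z,11E)-7,11-dimethyl-4-(6-methylhepta-1,5-dien-2-yl)cyclotetradeca-1,7,11-triene-1-carboxylic acid | C=C(CCC=C(C)C)[C@H]1C/C=C(\C(=O)O)CC/C=C(\C)CC/C=C(/C)CC1 | target

**Step count**
Total: 24 steps. Longest linear sequence: 18 steps (steps 1–4, 8, 9, 13–24, from nerol).

**Steps most likely to fail**

1. Step 20 (macrocyclisation). Intermolecular alkylation may outrun ring closure, the basic anion may cause elimination at the allylic bromide, or the sulfonyl allyl anion may lose its Z geometry before it is alkylated. The fallback closes the same C9–C10 bond reductively, without a carbanion, and sets out from 24. Acid methanolysis (pyridinium p-toluenesulfonate, MeOH) would remove the tert-butyldimethylsilyl group and give the C9,C10-diol F1. CBr4/PPh3 would convert both allylic alcohols into the bis(allylic bromide) F2. Slow addition of F2 to Ni(CO)4 (zerovalent nickel) in N-methylpyrrolidone at 50 °C should couple the two primary allyl termini and give the macrocyclic silyl ether 31 directly, where the route is rejoined before step 22. The geometry of the two allylic alkenes would have to be verified after this coupling.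

2. Step 8 (conjugate alkenylation). Transmetalation and insertion of the α-branched alkenyl group may be slower than protodeboronation, and facial discrimination on the flexible acyclic enoate may be incomplete. The fallback is an auxiliary-controlled, copper-mediated conjugate addition that sets out from aldehyde 4 and ketone 7. Horner–Wadsworth–Emmons reaction of 4 with diethyl {2-oxo-2-[(4S)-2-oxo-4-phenyl-1,3-oxazolidin-3-yl]ethyl}phosphonate (LiCl, i-Pr2NEt, MeCN) would give the E-N-enoyl oxazolidinone F3. Ketone 7 would be condensed with 2,4,6-triisopropylbenzenesulfonohydrazide to the sulfonylhydrazone F4, which in a Shapiro reaction (n-BuLi, 2 equiv, THF, −78 to 0 °C) gives the alkenyllithium F5; MgBr2·OEt2 converts this into the alkenylmagnesium bromide F6. With CuBr·SMe2 in THF/Me2S at −78 to −20 °C, F6 should add to the chelated s-cis enoyl imide on the face opposite the phenyl group and give the imide adduct F7 with C1 as R. LiBH4 would release the auxiliary and give the primary alcohol F8, and Dess–Martin periodinane would oxidise it to aldehyde 13, where the route is rejoined before step 13.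

3. Step 13 (Z-selective olefination). With the α-branched phosphonate the kinetic preference for the Z-enoate may erode, which would give geometric mixtures of 21 that are hard to separate. The fallback builds C3=C4 stereospecifically from an alkyne and sets out from 13 and 16. Corey–Fuchs reaction (CBr4, PPh3) would give the 1,1-dibromoalkene F9, n-BuLi (2 equiv) the lithium acetylide F10, and methyl chloroformate the ynoate F11. Syn-hydrostannation (Bu3SnH, Pd(PPh3)4 cat.) places tin α to the ester and gives the α-stannyl enoate F12, and iododestannylation (I2, CH2Cl2, 0 °C) with retention gives the α-iodo enoate F13 with C2 cis to CO2Me. Bromide 16 would be converted by Finkelstein exchange (NaI, acetone) into the homoallylic iodide F14 and by zinc insertion into the alkylzinc iodide F15. Negishi coupling of the iodo enoate with this zinc reagent (PdCl2[(Ph2PC5H4)2Fe] cat., THF) should give 21 with the alkene geometry retained, where the route is rejoined before step 14.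

**Further compounds**
F1 | step 20 | seco C9,C10-diol (C4 CH2OSi(t-Bu)Ph2) | C=C(CCC=C(C)C)[C@H](CC/C(C)=C\CO)C/C=C(\CO[Si](c1ccccc1)(c1ccccc1)C(C)(C)C)CC/C=C(\C)CO
F2 | step 20 | seco C9,C10-bis(allylic bromide) | C=C(CCC=C(C)C)[C@H](CC/C(C)=C\CBr)C/C=C(\CO[Si](c1ccccc1)(c1ccccc1)C(C)(C)C)CC/C=C(\C)CBr
F3 | step 8 | (4S)-3-[(2E,6Z)-8-[(4-methoxybenzyl)oxy]-6-methylocta-2,6-dienoyl]-4-phenyl-1,3-oxazolidin-2-one | O=C(/C=C/CC/C(C)=C\COCc1ccc(OC)cc1)N1C(=O)OC[C@@H]1c1ccccc1
F4 | step 8 | 6-methylhept-5-en-2-one 2,4,6-triisopropylbenzenesulfonylhydrazone | CC(CCC=C(C)C)=NNS(=O)(=O)c1c(C(C)C)cc(C(C)C)cc1C(C)C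
F5 | step 8 | (6-methylhepta-1,5-dien-2-yl)lithium | [Li]C(=C)CCC=C(C)C
F6 | step 8 | (6-methylhepta-1,5-dien-2-yl)magnesium bromide | C=C(CCC=C(C)C)[Mg]Br
F7 | step 8 | (4S)-3-[(3R,6Z)-8-[(4-methoxybenzyl)oxy]-6-methyl-3-(6-methylhepta-1,5-dien-2-yl)oct-6-enoyl]-4-phenyl-1,3-oxazolidin-2-one | C=C(CCC=C(C)C)[C@H](CC/C(C)=C\COCc1ccc(OC)cc1)CC(=O)N1C(=O)OC[C@@H]1c1ccccc1
F8 | step 8 | (3R,6Z)-8-[(4-methoxybenzyl)oxy]-6-methyl-3-(6-methylhepta-1,5-dien-2-yl)oct-6-en-1-ol | C=C(CCC=C(C)C)[C@H](CC/C(C)=C\COCc1ccc(OC)cc1)CCO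
F9 | step 13 | 1,1-dibromoalkene from 13 (C3=CBr2) | C=C(CCC=C(C)C)[C@H](CC/C(C)=C\COCc1ccc(OC)cc1)CC=C(Br)Br
F10 | step 13 | lithium acetylide (C3≡C4–Li) | C=C(CCC=C(C)C)[C@H](CC/C(C)=C\COCc1ccc(OC)cc1)CC#C[Li]
F11 | step 13 | methyl ynoate (C3≡C4–CO2Me) | C=C(CCC=C(C)C)[C@H](CC/C(C)=C\COCc1ccc(OC)cc1)CC#CC(=O)OC
F12 | step 13 | methyl α-(tributylstannyl) enoate (C2 cis to CO2Me) | C=C(CCC=C(C)C)[C@H](CC/C(C)=C\COCc1ccc(OC)cc1)C/C=C(\C(=O)OC)[Sn](CCCC)(CCCC)CCCC
F13 | step 13 | methyl α-iodo enoate (C2 cis to CO2Me) | C=C(CCC=C(C)C)[C@H](CC/C(C)=C\COCc1ccc(OC)cc1)C/C=C(\C(=O)OC)I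
F14 | step 13 | tert-butyl{[(2E)-5-iodo-2-methylpent-2-en-1-yl]oxy}dimethylsilane | CC(C)(C)[Si](C)(C)OC/C(C)=C/CCI
F15 | step 13 | {(3E)-5-[(tert-butyldimethylsilyl)oxy]-4-methylpent-3-en-1-yl}zinc iodide | CC(C)(C)[Si](C)(C)OC/C(C)=C/CC[Zn]I
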